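I chose to judge this flask by how much starting material its solid reagent can carry away, and I reckoned that first.

| flask | starting material | second substrate | solid reagent | remark | time |
|---|---|---|---|---|---|
| spring | 0.14 M | 0.028 M | 0.067 M | run made earlier |  |
| flask | 0.14 M | 0.0280 M | 0.133 M |  | 80 min |

spring run (percent of the starting material charged)

| time / min | target / % | starting material / % |
|---|---|---|
| 0.667 | 17 | 70 |
| 1.33 | 8 | 59 |
| 2.50 | 7 | 48 |
| 4.00 | 4 | 40 |
| 8.00 | 0 | 28 |

(standard deviation of a reading: 1.5 percentage points)

* time, not beyond 80 min, at which the flask holds most target
* the amount of target, in percent of the starting material charged, at that time

- given per volume of solution although it is solid: solid reagent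
- the earlier runs were read with a standard deviation of 1.5 percentage points
- at the start none of the solid reagent is in solution

Two extreme flasks can be done in the head. In one, each solid reagent takes one starting material and stops at target, so the flask could consume 95.0% of its charge. In the other, every target takes a further starting material, and the solid reagent is good for 190% of the starting material charged: this is the reach, twice the solid reagent charge divided by the starting material charge. The spring run lay between them: at 8.00 min it had lost 1.50 starting material per solid reagent as read, with target read at 0%. Since the reach of this flask is more than the whole charge of starting material, I expected the solid reagent not to stop the consumption of starting material in this flask, and target to be an early, passing peak.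

The forecast gave 17% at 0.33 min, on the ground that “the time axis compresses about twofold while peak height stays similar”.

The flask gave 22.7% at 1.04 min.

    starting material + partner ⇌ target (K = 11.0 M⁻¹, k = 0.890 M⁻¹ s⁻¹)
    second substrate + partner ⇌ second product (K = 44.0 M⁻¹, k = 5.90 M⁻¹ s⁻¹)
    solid reagent ⇌ partner, rate k3*(cs3 - [partner]) while solid is left; crystals form when [partner] > cs3 (solubility = 0.0600 M, k = 0.0680 s⁻¹)
    starting material + target → side product (k = 0.170 M⁻¹ s⁻¹)

At 0.378 min this flask made target 3.00 times faster than it used it up, each step taken net. Half of the turnover to side product up to the longest time was done by 1.87 min, and at 80.0 min the flask held 0.640% target, 1.30% starting material and 98.1% side product, as a reach of 190% allows.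

In the same flask with 0.033 M of solid reagent instead, the reach is 47.1%, which makes solid reagent the limiting reagent and gives 52.9% of the starting material as the reckoned remainder. That neighbour flask ended with 52.9% starting material and 47.1% side product, after a best of 7.79% target.

Readings and results come from a simulation with made-up constants, noise included.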